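**Retrosynthetic overview**

1. The C40 chain is cut twice by Wittig olefination: acetylenic C15 phosphonium salt + C10 dialdehyde (C11=C12), then C25 phosphonium salt + C15 dihydroxy aldehyde (C11'=C12').
2. Acetylenic ring: enyne ⇐ Sonogashira coupling of an enol triflate ⇐ (4R)-4-silyloxy-2,2,6-trimethylcyclohexanone ⇐ ring closure C1–C2 (carotenoid numbering) by reductive cyclisation of an acyclic isopropenyl ketone carrying a primary iodide.
3. Enabling feature: in the 3-hydroxy-β-ring (C1–C6) the gem-dimethyl carbon C1 is α to C6, which bears the alkyne and the C5=C6 bond and is therefore a latent ketone; C2 ends a C2–C3(O)–C4 unit that maps onto (R)-epichlorohydrin. Hydride addition to a C1=CH2 group creates the second methyl and the C1 enolate, which displaces iodide at C2.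
4. ε-Ring: taken from ketoisophorone; C3' is set by asymmetric transfer hydrogenation (as R, used as a relay), C6' by acetylide addition, 7'E by Red-Al, and C3' is then inverted.
5. Ring order: only the acetylenic ring is formed in the route (step 5); the ε-ring is carried through from ketoisophorone.

Key step: step 5

Remark 1: compounds 3–9 carry one uncontrolled methyl-bearing stereocentre (written without descriptor); it is erased in step 6.
Remark 2: metalated or deprotonated forms of a numbered compound or of a step's product (enolates, acetylides, ylides, alkoxides) are not numbered separately.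
Remark 3: minor Z isomers from the two Wittig steps are assumed to be removed by crystallisation or chromatography.

**Route**

Step 1
Reactants: 1 1-(morpholin-4-yl)propan-1-one; 2 (R)-epichlorohydrin
Product: 3 (4R)-5-chloro-4-hydroxy-2-methyl-1-(morpholin-4-yl)pentan-1-one
Conditions: LDA (1.05 equiv), THF, −78 °C; 2 (1.2 equiv), −78 → −15 °C; AcOH, −15 °C
Reagents that add atoms: none
Why: Amide enolate alkylation by epoxide opening: the lithium enolate attacks the unsubstituted epoxide carbon of 2 (SN2), the carbinol centre of 2 is untouched and becomes C3 (R) of the ring, and quenching below 0 °C should keep the chlorohydrin from closing to an epoxide.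

Step 2
Reactants: 3 (4R)-5-chloro-4-hydroxy-2-methyl-1-(morpholin-4-yl)pentan-1-one
Product: 4 (4R)-4-[(tert-butyldimethylsilyl)oxy]-5-chloro-2-methyl-1-(morpholin-4-yl)pentan-1-one
Conditions: TBSCl, imidazole, DMF, rt
Reagents that add atoms: tert-butyldimethylsilyl chloride, CC(C)(C)[Si](C)(C)Cl
Why: Standard imidazole-mediated silylation protects the secondary alcohol so that it can neither lactonise onto the amide nor displace the halide later.

Step 3
Reactants: 4 (4R)-4-[(tert-butyldimethylsilyl)oxy]-5-chloro-2-methyl-1-(morpholin-4-yl)pentan-1-one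
Product: 5 (4R)-4-[(tert-butyldimethylsilyl)oxy]-5-iodo-2-methyl-1-(morpholin-4-yl)pentan-1-one
Conditions: NaI (excess), butan-2-one, reflux, dark
Reagents that add atoms: sodium iodide, [Na+].[I-]
Why: Finkelstein halide exchange (SN2) turns the sluggish β-silyloxy chloride into the iodide needed for ring closure, before the sensitive enone is made.

Step 4
Reactants: 5 (4R)-4-[(tert-butyldimethylsilyl)oxy]-5-iodo-2-methyl-1-(morpholin-4-yl)pentan-1-one
Product: 7 (6R)-6-[(tert-butyldimethylsilyl)oxy]-7-iodo-2,4-dimethylhept-1-en-3-one, via magnesium hemiaminal alkoxide 6 (not isolated)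
Conditions: isopropenylmagnesium bromide (2 equiv), THF, 0 °C; poured into cold aq. NH4Cl/citric acid
Reagents that add atoms: isopropenylmagnesium bromide, C=C(C)[Mg]Br
Why: Morpholine amides behave like Weinreb amides: the Grignard reagent adds once to give a tetrahedral magnesium alkoxide that collapses to the enone only on acidic work-up, and a primary iodide does not react with an alkenyl Grignard reagent at 0 °C.

Step 5
Reactants: 7 (6R)-6-[(tert-butyldimethylsilyl)oxy]-7-iodo-2,4-dimethylhept-1-en-3-one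
Product: 9 (4R)-4-[(tert-butyldimethylsilyl)oxy]-2,2,6-trimethylcyclohexan-1-one, via lithium enolate 8 (not isolated)
Conditions: L-Selectride (1.05 equiv), THF, −78 °C (7 added dropwise); DMPU, −78 °C → rt
Reagents that add atoms: none
Why: The bulky borohydride should deliver hydride 1,4 to the unsubstituted =CH2 terminus of the 2-methylprop-2-enoyl unit (the carbonyl is shielded by its α'-branch), which creates the second methyl of the gem-dimethyl pair and, regiospecifically, the tetrasubstituted lithium enolate 8 at C1; this enolate then displaces the primary iodide at C2 by intramolecular SN2 C-alkylation and forms the quaternary carbon and the six-membered ring. The closest known reaction type is Selectride conjugate reduction followed by enolate alkylation (reductive alkylation of enones), run here intramolecularly. The ring closes in the 6-(enolendo)-exo-tet mode, which is favoured for enolates, whereas a five-membered analogue would O-alkylate. No new stereocentre of consequence is formed: C3 (R) comes from 2 and is not involved, and the methyl-bearing centre next to the carbonyl stays a mixture that step 6 removes. The step needs 1,4- over 1,2-reduction (bulky hydride, hindered carbonyl, slow inverse addition so that the enolate never meets excess enone), C- over O-alkylation (lithium counter-ion, iodide leaving group) and a fixed enolate position (set by the site of hydride addition, with no proton source to move it).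

Step 6
Reactants: 9 (4R)-4-[(tert-butyldimethylsilyl)oxy]-2,2,6-trimethylcyclohexan-1-one
Product: 10 (4R)-4-[(tert-butyldimethylsilyl)oxy]-2,6,6-trimethylcyclohex-1-en-1-yl trifluoromethanesulfonate
Conditions: KHMDS, THF, −78 → 0 °C; PhNTf2, −78 °C → rt
Reagents that add atoms: N-phenylbis(trifluoromethanesulfonimide), O=S(=O)(N(c1ccccc1)S(=O)(=O)C(F)(F)F)C(F)(F)F
Why: Regiospecific enol triflate formation: 9 has a single enolisable position, so deprotonation and O-triflation should give one tetrasubstituted enol triflate and remove the uncontrolled stereocentre.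

Step 7
Reactants: 10 (4R)-4-[(tert-butyldimethylsilyl)oxy]-2,6,6-trimethylcyclohex-1-en-1-yl trifluoromethanesulfonate; 11 (2E)-3-methylpent-2-en-4-yn-1-ol
Product: 12 (2E)-5-[(4R)-4-[(tert-butyldimethylsilyl)oxy]-2,6,6-trimethylcyclohex-1-en-1-yl]-3-methylpent-2-en-4-yn-1-ol
Conditions: Pd(PPh3)4 (5 mol %), CuI (10 mol %), Et3N, DMF, rt → 50 °C
Reagents that add atoms: none
Why: Sonogashira coupling of an enol triflate with a terminal alkyne, a known way to join 2,6,6-trimethylcyclohexenyl triflates to alkynes; the E geometry of 11 is not touched.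

Step 8
Reactants: 12 (2E)-5-[(4R)-4-[(tert-butyldimethylsilyl)oxy]-2,6,6-trimethylcyclohex-1-en-1-yl]-3-methylpent-2-en-4-yn-1-ol
Product: 14 [(2E)-5-[(4R)-4-hydroxy-2,6,6-trimethylcyclohex-1-en-1-yl]-3-methylpent-2-en-4-yn-1-yl]triphenylphosphonium bromide, via desilylated C15 diol 13 (not isolated)
Conditions: Ph3P·HBr (1.3 equiv), MeOH, rt
Reagents that add atoms: triphenylphosphine hydrobromide, c1ccc(cc1)[PH+](c1ccccc1)c1ccccc1.[Br-]
Why: Acidic methanol should cleave the TBS ether, and the primary allylic alcohol is converted through the allylic cation/bromide into the phosphonium salt (standard preparation of carotenoid C15 Wittig salts), while the non-allylic ring alcohol does not ionise.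

Step 9
Reactants: 14 [(2E)-5-[(4R)-4-hydroxy-2,6,6-trimethylcyclohex-1-en-1-yl]-3-methylpent-2-en-4-yn-1-yl]triphenylphosphonium bromide; 15 (2E,4E,6E)-2,7-dimethylocta-2,4,6-trienedial
Product: 16 (2E,4E,6E,8E,10E)-13-[(4R)-4-hydroxy-2,6,6-trimethylcyclohex-1-en-1-yl]-2,7,11-trimethyltrideca-2,4,6,8,10-pentaen-12-ynal
Conditions: 15 (3 equiv), NaOMe, CH2Cl2/MeOH, 0 °C → rt
Reagents that add atoms: none
Why: Wittig olefination of one formyl group of the symmetrical dialdehyde used in excess; the semi-stabilised ylide should give mainly the E alkene at C11=C12.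

Step 10
Reactants: 16 (2E,4E,6E,8E,10E)-13-[(4R)-4-hydroxy-2,6,6-trimethylcyclohex-1-en-1-yl]-2,7,11-trimethyltrideca-2,4,6,8,10-pentaen-12-ynal
Product: 17 (2E,4E,6E,8E,10E)-13-[(4R)-4-hydroxy-2,6,6-trimethylcyclohex-1-en-1-yl]-2,7,11-trimethyltrideca-2,4,6,8,10-pentaen-12-yn-1-ol
Conditions: NaBH4, MeOH/THF, 0 °C
Reagents that add atoms: none
Why: 1,2-Reduction of the conjugated aldehyde by borohydride; no other reducible group is present.

Step 11
Reactants: 17 (2E,4E,6E,8E,10E)-13-[(4R)-4-hydroxy-2,6,6-trimethylcyclohex-1-en-1-yl]-2,7,11-trimethyltrideca-2,4,6,8,10-pentaen-12-yn-1-ol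
Product: 18 [(2E,4E,6E,8E,10E)-13-[(4R)-4-hydroxy-2,6,6-trimethylcyclohex-1-en-1-yl]-2,7,11-trimethyltrideca-2,4,6,8,10-pentaen-12-yn-1-yl]triphenylphosphonium bromide
Conditions: Ph3P·HBr (1.1 equiv), MeOH/CH2Cl2, 0 °C → rt
Reagents that add atoms: triphenylphosphine hydrobromide, c1ccc(cc1)[PH+](c1ccccc1)c1ccccc1.[Br-]
Why: SN1-type conversion of the polyenylic primary alcohol into the terminal phosphonium salt, as used for apocarotenol Wittig salts; the ring alcohol is inert.

Step 12
Reactants: 19 2,6,6-trimethylcyclohex-2-ene-1,4-dione (ketoisophorone)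
Product: 20 (4R)-4-hydroxy-2,6,6-trimethylcyclohex-2-en-1-one
Conditions: RuCl[(R,R)-TsDPEN](p-cymene) (0.5 mol %), HCO2H/Et3N 5:2, CH2Cl2, rt
Reagents that add atoms: none
Why: Noyori asymmetric transfer hydrogenation should reduce the less hindered C4 carbonyl (C1 is flanked by a quaternary carbon and a methylated alkene carbon), and the (R,R)-ligand is expected to give the R alcohol by analogy with aryl and alkenyl ketones.

Step 13
Reactants: 20 (4R)-4-hydroxy-2,6,6-trimethylcyclohex-2-en-1-one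
Product: 21 (4R)-4-[(tert-butyldimethylsilyl)oxy]-2,6,6-trimethylcyclohex-2-en-1-one
Conditions: TBSCl, imidazole, DMF, rt
Reagents that add atoms: tert-butyldimethylsilyl chloride, CC(C)(C)[Si](C)(C)Cl
Why: Standard silylation; the silyl ether serves as the stereochemical relay for the next step.

Step 14
Reactants: 21 (4R)-4-[(tert-butyldimethylsilyl)oxy]-2,6,6-trimethylcyclohex-2-en-1-one; 11 (2E)-3-methylpent-2-en-4-yn-1-ol
Product: 22 (1R,4R)-4-[(tert-butyldimethylsilyl)oxy]-1-[(3E)-5-hydroxy-3-methylpent-3-en-1-yn-1-yl]-2,6,6-trimethylcyclohex-2-en-1-ol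
Conditions: 11 (1.3 equiv), n-BuLi (2.6 equiv), THF, −78 → 0 °C; 21, −78 → 0 °C; H2O
Reagents that add atoms: none
Why: 1,2-Addition of the lithium acetylide (dianion of 11) to a carbonyl that cannot be enolised; attack is expected anti to the pseudo-axial C6 methyl of the half-chair in which the silyloxy group is pseudo-equatorial, i.e. on the face syn to OTBS, which sets the tertiary carbinol as 1R with its hydroxyl trans to the silyloxy group.

Step 15
Reactants: 22 (1R,4R)-4-[(tert-butyldimethylsilyl)oxy]-1-[(3E)-5-hydroxy-3-methylpent-3-en-1-yn-1-yl]-2,6,6-trimethylcyclohex-2-en-1-ol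
Product: 23 (1R,4R)-4-[(tert-butyldimethylsilyl)oxy]-1-[(1E,3E)-5-hydroxy-3-methylpenta-1,3-dien-1-yl]-2,6,6-trimethylcyclohex-2-en-1-ol
Conditions: Red-Al, THF, 0 °C → rt; aq. Rochelle salt
Reagents that add atoms: none
Why: Alkoxide-directed trans-hydroalumination of the propargylic alcohol followed by protonation should give the E alkene, as in abscisic-acid-type side-chain syntheses; the silyl ether and the stereocentres are not affected.

Step 16
Reactants: 23 (1R,4R)-4-[(tert-butyldimethylsilyl)oxy]-1-[(1E,3E)-5-hydroxy-3-methylpenta-1,3-dien-1-yl]-2,6,6-trimethylcyclohex-2-en-1-ol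
Product: 24 (2E,4E)-5-[(1R,4R)-4-[(tert-butyldimethylsilyl)oxy]-1-hydroxy-2,6,6-trimethylcyclohex-2-en-1-yl]-3-methylpenta-2,4-dienal
Conditions: activated MnO2, CH2Cl2, rt
Reagents that add atoms: none
Why: MnO2 oxidises only the primary dienylic alcohol; the tertiary alcohol cannot be oxidised and the secondary one is silylated.

Step 17
Reactants: 24 (2E,4E)-5-[(1R,4R)-4-[(tert-butyldimethylsilyl)oxy]-1-hydroxy-2,6,6-trimethylcyclohex-2-en-1-yl]-3-methylpenta-2,4-dienal
Product: 25 (2E,4E)-5-[(1R,4R)-1,4-dihydroxy-2,6,6-trimethylcyclohex-2-en-1-yl]-3-methylpenta-2,4-dienal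
Conditions: TBAF, AcOH, THF, 0 °C → rt
Reagents that add atoms: none
Why: Fluoride cleaves the Si–O bond, and acetic acid buffering protects the dienal from base.

Step 18
Reactants: 25 (2E,4E)-5-[(1R,4R)-1,4-dihydroxy-2,6,6-trimethylcyclohex-2-en-1-yl]-3-methylpenta-2,4-dienal
Product: 26 (1S,4R)-4-hydroxy-3,5,5-trimethyl-4-[(1E,3E)-3-methyl-5-oxopenta-1,3-dien-1-yl]cyclohex-2-en-1-yl 4-nitrobenzoate
Conditions: 4-nitrobenzoic acid, PPh3, DIAD, toluene/THF, −20 °C → rt
Reagents that add atoms: 4-nitrobenzoic acid, OC(=O)c1ccc(cc1)[N+](=O)[O-]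
Why: Mitsunobu reaction: the secondary allylic alcohol is activated as an alkoxyphosphonium ion and displaced by 4-nitrobenzoate with inversion (SN2), which converts the relay centre into the required C3' S configuration (hydroxyls now cis); the tertiary alcohol and the aldehyde do not react.

Step 19
Reactants: 26 (1S,4R)-4-hydroxy-3,5,5-trimethyl-4-[(1E,3E)-3-methyl-5-oxopenta-1,3-dien-1-yl]cyclohex-2-en-1-yl 4-nitrobenzoate
Product: 27 (2E,4E)-5-[(1R,4S)-1,4-dihydroxy-2,6,6-trimethylcyclohex-2-en-1-yl]-3-methylpenta-2,4-dienal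
Conditions: K2CO3 (cat.), MeOH, 0 °C
Reagents that add atoms: none
Why: Base-catalysed methanolysis of the activated 4-nitrobenzoate frees the inverted alcohol without touching the stereocentres.

Step 20
Reactants: 18 [(2E,4E,6E,8E,10E)-13-[(4R)-4-hydroxy-2,6,6-trimethylcyclohex-1-en-1-yl]-2,7,11-trimethyltrideca-2,4,6,8,10-pentaen-12-yn-1-yl]triphenylphosphonium bromide; 27 (2E,4E)-5-[(1R,4S)-1,4-dihydroxy-2,6,6-trimethylcyclohex-2-en-1-yl]-3-methylpenta-2,4-dienal
Product: 28 all-E-(3R,3'S,6'R)-7,8-didehydro-β,ε-carotene-3,3',6'-triol (CNP0113828.1)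
Conditions: NaOMe (excess), CH2Cl2/MeOH, 0 °C → rt, dark, N2
Reagents that add atoms: none
Why: Wittig olefination between the C25 ylide and the C15 aldehyde forms the C11'=C12' bond, excess methoxide covers the three free hydroxyl groups, and the semi-stabilised ylide should give mainly the E alkene.

**Compound list**

1 | 1-(morpholin-4-yl)propan-1-one | CCC(=O)N1CCOCC1 | starting material
2 | (R)-epichlorohydrin, (2R)-2-(chloromethyl)oxirane | ClC[C@H]1CO1 | starting material
3 | (4R)-5-chloro-4-hydroxy-2-methyl-1-(morpholin-4-yl)pentan-1-one | ClC[C@H](O)CC(C)C(=O)N1CCOCC1 | intermediate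
4 | (4R)-4-[(tert-butyldimethylsilyl)oxy]-5-chloro-2-methyl-1-(morpholin-4-yl)pentan-1-one | ClC[C@H](O[Si](C)(C)C(C)(C)C)CC(C)C(=O)N1CCOCC1 | intermediate
5 | (4R)-4-[(tert-butyldimethylsilyl)oxy]-5-iodo-2-methyl-1-(morpholin-4-yl)pentan-1-one | IC[C@H](O[Si](C)(C)C(C)(C)C)CC(C)C(=O)N1CCOCC1 | intermediate
6 | bromomagnesium (6R)-6-[(tert-butyldimethylsilyl)oxy]-7-iodo-2,4-dimethyl-3-(morpholin-4-yl)hept-1-en-3-olate | IC[C@H](O[Si](C)(C)C(C)(C)C)CC(C)C(O[Mg]Br)(N1CCOCC1)C(C)=C | intermediate
7 | (6R)-6-[(tert-butyldimethylsilyl)oxy]-7-iodo-2,4-dimethylhept-1-en-3-one | IC[C@H](O[Si](C)(C)C(C)(C)C)CC(C)C(=O)C(C)=C | intermediate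
8 | lithium (6R)-6-[(tert-butyldimethylsilyl)oxy]-7-iodo-2,4-dimethylhept-2-en-3-olate | IC[C@H](O[Si](C)(C)C(C)(C)C)CC(C)C([O-])=C(C)C.[Li+] | intermediate
9 | (4R)-4-[(tert-butyldimethylsilyl)oxy]-2,2,6-trimethylcyclohexan-1-one | CC1C[C@@H](O[Si](C)(C)C(C)(C)C)CC(C)(C)C1=O | intermediate
10 | (4R)-4-[(tert-butyldimethylsilyl)oxy]-2,6,6-trimethylcyclohex-1-en-1-yl trifluoromethanesulfonate | FC(F)(F)S(=O)(=O)OC1=C(C)C[C@@H](O[Si](C)(C)C(C)(C)C)CC1(C)C | intermediate
11 | (2E)-3-methylpent-2-en-4-yn-1-ol | OC/C=C(\C)C#C | starting material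
12 | (2E)-5-[(4R)-4-[(tert-butyldimethylsilyl)oxy]-2,6,6-trimethylcyclohex-1-en-1-yl]-3-methylpent-2-en-4-yn-1-ol | OC/C=C(\C)C#CC1=C(C)C[C@@H](O[Si](C)(C)C(C)(C)C)CC1(C)C | intermediate
13 | (1R)-4-[(3E)-5-hydroxy-3-methylpent-3-en-1-yn-1-yl]-3,5,5-trimethylcyclohex-3-en-1-ol | OC/C=C(\C)C#CC1=C(C)C[C@@H](O)CC1(C)C | intermediate
14 | [(2E)-5-[(4R)-4-hydroxy-2,6,6-trimethylcyclohex-1-en-1-yl]-3-methylpent-2-en-4-yn-1-yl]triphenylphosphonium bromide | [Br-].c1ccccc1[P+](c1ccccc1)(c1ccccc1)C/C=C(\C)C#CC1=C(C)C[C@@H](O)CC1(C)C | intermediate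
15 | (2E,4E,6E)-2,7-dimethylocta-2,4,6-trienedial | O=C/C(C)=C/C=C/C=C(\C)C=O | starting material
16 | (2E,4E,6E,8E,10E)-13-[(4R)-4-hydroxy-2,6,6-trimethylcyclohex-1-en-1-yl]-2,7,11-trimethyltrideca-2,4,6,8,10-pentaen-12-ynal | O=C/C(C)=C/C=C/C=C(C)/C=C/C=C(\C)C#CC1=C(C)C[C@@H](O)CC1(C)C | intermediate
17 | (2E,4E,6E,8E,10E)-13-[(4R)-4-hydroxy-2,6,6-trimethylcyclohex-1-en-1-yl]-2,7,11-trimethyltrideca-2,4,6,8,10-pentaen-12-yn-1-ol | OC/C(C)=C/C=C/C=C(C)/C=C/C=C(\C)C#CC1=C(C)C[C@@H](O)CC1(C)C | intermediate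
18 | [(2E,4E,6E,8E,10E)-13-[(4R)-4-hydroxy-2,6,6-trimethylcyclohex-1-en-1-yl]-2,7,11-trimethyltrideca-2,4,6,8,10-pentaen-12-yn-1-yl]triphenylphosphonium bromide | [Br-].c1ccccc1[P+](c1ccccc1)(c1ccccc1)C/C(C)=C/C=C/C=C(C)/C=C/C=C(\C)C#CC1=C(C)C[C@@H](O)CC1(C)C | intermediate
19 | 2,6,6-trimethylcyclohex-2-ene-1,4-dione (ketoisophorone) | CC1=CC(=O)CC(C)(C)C1=O | starting material
20 | (4R)-4-hydroxy-2,6,6-trimethylcyclohex-2-en-1-one | CC1=C[C@H](O)CC(C)(C)C1=O | intermediate
21 | (4R)-4-[(tert-butyldimethylsilyl)oxy]-2,6,6-trimethylcyclohex-2-en-1-one | CC1=C[C@H](O[Si](C)(C)C(C)(C)C)CC(C)(C)C1=O | intermediate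
22 | (1R,4R)-4-[(tert-butyldimethylsilyl)oxy]-1-[(3E)-5-hydroxy-3-methylpent-3-en-1-yn-1-yl]-2,6,6-trimethylcyclohex-2-en-1-ol | CC1=C[C@H](O[Si](C)(C)C(C)(C)C)CC(C)(C)[C@]1(O)C#C/C(C)=C/CO | intermediate
23 | (1R,4R)-4-[(tert-butyldimethylsilyl)oxy]-1-[(1E,3E)-5-hydroxy-3-methylpenta-1,3-dien-1-yl]-2,6,6-trimethylcyclohex-2-en-1-ol | CC1=C[C@H](O[Si](C)(C)C(C)(C)C)CC(C)(C)[C@]1(O)/C=C/C(C)=C/CO | intermediate
24 | (2E,4E)-5-[(1R,4R)-4-[(tert-butyldimethylsilyl)oxy]-1-hydroxy-2,6,6-trimethylcyclohex-2-en-1-yl]-3-methylpenta-2,4-dienal | CC1=C[C@H](O[Si](C)(C)C(C)(C)C)CC(C)(C)[C@]1(O)/C=C/C(C)=C/C=O | intermediate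
25 | (2E,4E)-5-[(1R,4R)-1,4-dihydroxy-2,6,6-trimethylcyclohex-2-en-1-yl]-3-methylpenta-2,4-dienal | CC1=C[C@H](O)CC(C)(C)[C@]1(O)/C=C/C(C)=C/C=O | intermediate
26 | (1S,4R)-4-hydroxy-3,5,5-trimethyl-4-[(1E,3E)-3-methyl-5-oxopenta-1,3-dien-1-yl]cyclohex-2-en-1-yl 4-nitrobenzoate | CC1=C[C@@H](OC(=O)c2ccc(cc2)[N+](=O)[O-])CC(C)(C)[C@]1(O)/C=C/C(C)=C/C=O | intermediate
27 | (2E,4E)-5-[(1R,4S)-1,4-dihydroxy-2,6,6-trimethylcyclohex-2-en-1-yl]-3-methylpenta-2,4-dienal | CC1=C[C@@H](O)CC(C)(C)[C@]1(O)/C=C/C(C)=C/C=O | intermediate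
28 | all-E-(3R,3'S,6'R)-7,8-didehydro-β,ε-carotene-3,3',6'-triol | CC1=C[C@@H](O)CC(C)(C)[C@]1(O)/C=C/C(C)=C/C=C/C(C)=C/C=C/C=C(C)/C=C/C=C(\C)C#CC1=C(C)C[C@@H](O)CC1(C)C | target

**Step count and risks**

Total step count: 20. Longest linear sequence: 12 steps (steps 1–11 and 20); the ε-ring branch has 9 (steps 12–19 and 20).

Steps most likely to fail:

Step 5. 1,2-Reduction of the enone or hydride attack at the C–I bond may compete with 1,4-delivery, and the borane-complexed enolate may alkylate slowly or on oxygen. The fallback sets out from 7 and comes back at 9 and separates reduction from bond formation. Conjugate reduction of 7 with Stryker's reagent ([(Ph3P)CuH]6, wet benzene, rt), in which water protonates the copper enolate, should give (6R)-6-[(tert-butyldimethylsilyl)oxy]-7-iodo-2,4-dimethylheptan-3-one F1. F1 is then cyclised under equilibrating conditions (t-BuOK, t-BuOH/THF, 0 °C → rt): the two possible enolates interconvert, only the C1 enolate can close a six-membered ring, and the protic medium disfavours O-alkylation.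

Step 18. The activated allylic alcohol may ionise (loss of stereochemical fidelity, elimination to a diene) or be captured by the neighbouring tertiary hydroxyl instead of undergoing SN2 displacement, because the required approach to C3' is hindered by the syn-axial C1' methyl group.

Step 14. The facial selectivity of the acetylide addition may be poor or reversed (attack anti to the silyloxy group). The fallback sets out from 19 and comes back at 27 and uses the other enantiomeric series without any inversion. Transfer hydrogenation of 19 with RuCl[(S,S)-TsDPEN](p-cymene) should give (4S)-4-hydroxy-2,6,6-trimethylcyclohex-2-en-1-one F2, which is silylated to (4S)-4-[(tert-butyldimethylsilyl)oxy]-2,6,6-trimethylcyclohex-2-en-1-one F3. Acetylide addition anti to the silyloxy group then gives directly the cis-configured (1R,4S)-4-[(tert-butyldimethylsilyl)oxy]-1-[(3E)-5-hydroxy-3-methylpent-3-en-1-yn-1-yl]-2,6,6-trimethylcyclohex-2-en-1-ol F4. Red-Al gives (1R,4S)-4-[(tert-butyldimethylsilyl)oxy]-1-[(1E,3E)-5-hydroxy-3-methylpenta-1,3-dien-1-yl]-2,6,6-trimethylcyclohex-2-en-1-ol F5, MnO2 gives (2E,4E)-5-[(1R,4S)-4-[(tert-butyldimethylsilyl)oxy]-1-hydroxy-2,6,6-trimethylcyclohex-2-en-1-yl]-3-methylpenta-2,4-dienal F6, and desilylation (TBAF, AcOH) gives 27, so that steps 18 and 19 are not needed.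

Further compounds
F1 | step 5 | (6R)-6-[(tert-butyldimethylsilyl)oxy]-7-iodo-2,4-dimethylheptan-3-one | IC[C@H](O[Si](C)(C)C(C)(C)C)CC(C)C(=O)C(C)C
F2 | step 14 | (4S)-4-hydroxy-2,6,6-trimethylcyclohex-2-en-1-one | CC1=C[C@@H](O)CC(C)(C)C1=O
F3 | step 14 | (4S)-4-[(tert-butyldimethylsilyl)oxy]-2,6,6-trimethylcyclohex-2-en-1-one | CC1=C[C@@H](O[Si](C)(C)C(C)(C)C)CC(C)(C)C1=O
F4 | step 14 | (1R,4S)-4-[(tert-butyldimethylsilyl)oxy]-1-[(3E)-5-hydroxy-3-methylpent-3-en-1-yn-1-yl]-2,6,6-trimethylcyclohex-2-en-1-ol | CC1=C[C@@H](O[Si](C)(C)C(C)(C)C)CC(C)(C)[C@]1(O)C#C/C(C)=C/CO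
F5 | step 14 | (1R,4S)-4-[(tert-butyldimethylsilyl)oxy]-1-[(1E,3E)-5-hydroxy-3-methylpenta-1,3-dien-1-yl]-2,6,6-trimethylcyclohex-2-en-1-ol | CC1=C[C@@H](O[Si](C)(C)C(C)(C)C)CC(C)(C)[C@]1(O)/C=C/C(C)=C/CO
F6 | step 14 | (2E,4E)-5-[(1R,4S)-4-[(tert-butyldimethylsilyl)oxy]-1-hydroxy-2,6,6-trimethylcyclohex-2-en-1-yl]-3-methylpenta-2,4-dienal | CC1=C[C@@H](O[Si](C)(C)C(C)(C)C)CC(C)(C)[C@]1(O)/C=C/C(C)=C/C=O
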